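Ring A of the flavone is disconnected to open-chain carbons: C4a and C8a are the C5=C6 bond of a 4-pyranone, C5 and C8 its diazoacetyl group, C6 and C7 a 1-methoxyalkyne. The feature exploited is the sequence 5-OH, 6-alkyl, 7-OMe, 8-H around ring A (C4a, C5, C6, C7, C8, C8a), which is the phenol, ortho-alkyl, meta-alkoxy pattern that a vinylketene and ynol ether benzannulation delivers. One operation should close ring A, form C5–C6, C7–C8 and C4a–C5, and fix every ring A substituent, so no 6- versus 8-alkylation or 5-O versus 7-O differentiation is needed. The precursor is a 2-aryl-3-prenyl-4-pyranone carrying the diazoacetyl group at C6, with the ring B phenols as allyl ethers.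

Key step: step 10

Assumption: epoxide 15 is drawn as its (R)-enantiomer so that every structure is defined; the racemate would serve equally, because this carbinol centre is oxidised to the ketone in step 12.

Step 1
Reactants: 1 2',4'-dihydroxyacetophenone
Product: 2 1-[2,4-bis(allyloxy)phenyl]ethanone
Conditions: allyl bromide (2.5 equiv), K2CO3 (3 equiv), DMF, 60 °C
Reagents that add atoms: allyl bromide, C=CCBr
Why: Williamson ether synthesis in which warm carbonate in DMF alkylates both the free 4-OH and the hydrogen-bonded 2-OH; allyl ethers are chosen because they survive strong base, the weak acid of the pyranone closure and the photolysis, and leave at the end under neutral conditions.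

Step 2
Reactants: 2 1-[2,4-bis(allyloxy)phenyl]ethanone; 3 ethyl acetate
Product: 4 1-[2,4-bis(allyloxy)phenyl]butane-1,3-dione
Conditions: NaH (2.5 equiv), 3 (5 equiv), THF, reflux; 1 M HCl work-up
Reagents that add atoms: none
Why: crossed Claisen condensation of the methyl ketone enolate with the ester, driven forward by deprotonation of the β-diketone that forms.

Step 3
Reactants: 4 1-[2,4-bis(allyloxy)phenyl]butane-1,3-dione; 5 prenyl bromide (1-bromo-3-methylbut-2-ene)
Product: 6 1-[2,4-bis(allyloxy)phenyl]-2-(3-methylbut-2-enyl)butane-1,3-dione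
Conditions: 5 (1.05 equiv), K2CO3, acetone, 50 °C
Reagents that add atoms: none
Why: SN2 C-alkylation of the stabilised β-diketone enolate by a soft allylic bromide, with one equivalent of bromide to curb dialkylation and O-alkylation.

Step 4
Reactants: 6 1-[2,4-bis(allyloxy)phenyl]-2-(3-methylbut-2-enyl)butane-1,3-dione; 7 diethyl oxalate
Product: 9 ethyl 6-[2,4-bis(allyloxy)phenyl]-5-(3-methylbut-2-enyl)-4-oxo-4H-pyran-2-carboxylate, via triketo ester 8 (not isolated)
Conditions: LiN(iPr)2 (3 equiv), THF, −78 to −20 °C; inverse addition to 7 (3 equiv), −78 °C; AcOH quench; then AcOH, 60 °C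
Reagents that add atoms: none
Why: the 1,3-dianion of the diketone is acylated at its terminal carbon by the oxalate (Claisen condensation of a β-diketone dianion) and the 1,3,5-tricarbonyl chain then cyclodehydrates in weak acid to the 4-pyranone, conditions chosen to be too mild to protonate the prenyl alkene.

Step 5
Reactants: 9 ethyl 6-[2,4-bis(allyloxy)phenyl]-5-(3-methylbut-2-enyl)-4-oxo-4H-pyran-2-carboxylate
Product: 10 6-[2,4-bis(allyloxy)phenyl]-5-(3-methylbut-2-enyl)-4-oxo-4H-pyran-2-carboxylic acid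
Conditions: LiOH·H2O (1.3 equiv), THF/H2O, 0 °C; then 1 M HCl to pH 3, 0 °C
Reagents that add atoms: lithium hydroxide (hydroxide oxygen), [Li+].[OH-]
Why: saponification of an activated heteroaryl ester, run cold with near-stoichiometric hydroxide to limit conjugate attack on the pyranone ring.

Step 6
Reactants: 10 6-[2,4-bis(allyloxy)phenyl]-5-(3-methylbut-2-enyl)-4-oxo-4H-pyran-2-carboxylic acid
Product: 12 2-[2,4-bis(allyloxy)phenyl]-6-(2-diazoacetyl)-3-(3-methylbut-2-enyl)-4H-pyran-4-one, via acid chloride 11 (not isolated)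
Conditions: 1-chloro-N,N,2-trimethylprop-1-en-1-amine (1.2 equiv), CH2Cl2, 0 °C to rt; then CH2N2 (3 equiv), Et2O, 0 °C
Reagents that add atoms: diazomethane, C=[N+]=[N-]
Why: neutral conversion of the acid into its chloride (no HCl is released onto the prenyl group) followed by acylation of diazomethane, the first stage of an Arndt–Eistert sequence, with excess diazomethane taking up the HCl formed.

Step 7
Reactants: 13 chloroacetaldehyde dimethyl acetal
Product: 14 methoxyacetylene
Conditions: NaNH2 (3.2 equiv), liquid NH3, −33 °C; cold sat. aq. NaCl; distil into cold THF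
Reagents that add atoms: none
Why: two successive base-induced eliminations (methanol, then HCl) give the alkoxyalkyne, held as its sodium acetylide until the aqueous quench, which is the standard preparation of 1-alkoxyalkynes from haloacetals.

Step 8
Reactants: 14 methoxyacetylene; 15 (R)-2-isopropyloxirane
Product: 17 (4S)-1-methoxy-5-methylhex-1-yn-4-ol, via lithium methoxyacetylide 16 (not isolated)
Conditions: 14 (1.3 equiv), n-BuLi, THF, −78 °C; BF3·OEt2 (1.3 equiv), then 15, −78 °C; sat. aq. NaHCO3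
Reagents that add atoms: none
Why: BF3-assisted SN2 opening of the epoxide by the lithium acetylide at the unsubstituted carbon, which leaves the carbinol centre of 15 untouched so that its configuration is carried into 17 (the descriptor changes from R to S only through the priority switch).

Step 9
Reactants: 17 (4S)-1-methoxy-5-methylhex-1-yn-4-ol
Product: 18 tert-butyl{[(4S)-1-methoxy-5-methylhex-1-yn-4-yl]oxy}dimethylsilane
Conditions: TBSCl, imidazole, DMF, rt
Reagents that add atoms: tert-butyldimethylsilyl chloride, CC(C)(C)[Si](C)(C)Cl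
Why: standard silylation of a secondary alcohol under basic conditions that the acid-sensitive ynol ether tolerates, so that no free hydroxyl can add to the ketene of step 10.

Step 10
Reactants: 12 2-[2,4-bis(allyloxy)phenyl]-6-(2-diazoacetyl)-3-(3-methylbut-2-enyl)-4H-pyran-4-one; 18 tert-butyl{[(4S)-1-methoxy-5-methylhex-1-yn-4-yl]oxy}dimethylsilane
Product: 22 2-[2,4-bis(allyloxy)phenyl]-6-[(2S)-2-(tert-butyldimethylsilyloxy)-3-methylbutyl]-5-hydroxy-7-methoxy-3-(3-methylbut-2-enyl)-4H-chromen-4-one, via pyranylketene 19 (not isolated), via cyclobutenone 20 (not isolated), via dienylketene 21 (not isolated)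
Conditions: 18 (2.5 equiv), hν (420 nm LEDs), degassed ClCH2CH2Cl, 20 °C; then 80 °C in the dark
Reagents that add atoms: none
Why: Proposed new method: excitation of the diazoketone expels N2 with 1,2-shift of the pyranyl group (Wolff rearrangement) to give ketene 19, whose central carbon (future C5) is attacked by the alkyl-bearing, nucleophilic carbon of ynol ether 18 in a [2+2] cycloaddition that gives 3-methoxycyclobutenone 20 and forms C5–C6 and C7–C8; on warming, 20 opens reversibly by four-electron electrocyclic cleavage to dienylketene 21, which closes across the pyranone C5=C6 bond to form C4a–C5, and enolisation of the cyclohexadienone gives the hydrogen-bonded 5-phenol. The closest known reaction type is the Danheiser benzannulation in its photochemical α-diazoketone variant, established for aryl and five-membered heteroaryl diazoketones but not for a 4-pyranone. Ring A is closed by a thermal six-electron electrocyclisation followed by tautomerisation, and no stereocentre is created (the transient C4 centre of 20 is lost and the silyloxy centre of 18 is a spectator). The selectivity needed is the orientation of the [2+2] step, which the donor oxygen of the ynol ether secures by making its β-carbon the nucleophile, so that the alkyl group ends at C6 and the methoxy group at C7. The weakly aromatic pyranone double bond should enter the electrocyclisation more readily than a benzene ring, irradiation at 420 nm (where only the diazoketone is expected to absorb) keeps the pyranone out of the photochemistry, and the separate dark thermal stage lets the phenol appear only after the ketene is consumed.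

Step 11
Reactants: 22 2-[2,4-bis(allyloxy)phenyl]-6-[(2S)-2-(tert-butyldimethylsilyloxy)-3-methylbutyl]-5-hydroxy-7-methoxy-3-(3-methylbut-2-enyl)-4H-chromen-4-one
Product: 23 2-[2,4-bis(allyloxy)phenyl]-5-hydroxy-6-[(2S)-2-hydroxy-3-methylbutyl]-7-methoxy-3-(3-methylbut-2-enyl)-4H-chromen-4-one
Conditions: TBAF (2.5 equiv), THF, 0 °C to rt; aqueous work-up
Reagents that add atoms: none
Why: fluoride-induced cleavage of the Si–O bond, to which the allyl ethers, the prenyl group and the chelated phenol are inert.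

Step 12
Reactants: 23 2-[2,4-bis(allyloxy)phenyl]-5-hydroxy-6-[(2S)-2-hydroxy-3-methylbutyl]-7-methoxy-3-(3-methylbut-2-enyl)-4H-chromen-4-one
Product: 24 2-[2,4-bis(allyloxy)phenyl]-5-hydroxy-7-methoxy-6-(3-methyl-2-oxobutyl)-3-(3-methylbut-2-enyl)-4H-chromen-4-one
Conditions: Dess–Martin periodinane (1.3 equiv), NaHCO3, CH2Cl2, 0 °C to rt
Reagents that add atoms: none
Why: buffered hypervalent-iodine oxidation of a secondary alcohol to the ketone, which also removes the only stereocentre; the 5-OH is tied up in a hydrogen bond to the C4 carbonyl and the ring B phenols are still allylated, so no phenol oxidation is expected.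

Step 13
Reactants: 24 2-[2,4-bis(allyloxy)phenyl]-5-hydroxy-7-methoxy-6-(3-methyl-2-oxobutyl)-3-(3-methylbut-2-enyl)-4H-chromen-4-one
Product: 25 2-(2,4-dihydroxyphenyl)-5-hydroxy-7-methoxy-6-(3-methyl-2-oxobutyl)-3-(3-methylbut-2-enyl)-4H-chromen-4-one (CNP0291994.0)
Conditions: Pd(PPh3)4 (5 mol%), morpholine (6 equiv), THF, rt
Reagents that add atoms: none
Why: Tsuji–Trost deallylation in which zerovalent palladium ionises the two aryl allyl ethers and morpholine traps the allyl units, under neutral conditions that spare the trisubstituted prenyl alkene, the methyl ether and the ortho-hydroxybenzyl ketone (which acid could close to a benzofuran).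

Compound list
1 | 2',4'-dihydroxyacetophenone | CC(=O)c1ccc(O)cc1O | starting material
2 | 1-[2,4-bis(allyloxy)phenyl]ethanone | CC(=O)c1ccc(OCC=C)cc1OCC=C | intermediate
3 | ethyl acetate | CCOC(C)=O | starting material
4 | 1-[2,4-bis(allyloxy)phenyl]butane-1,3-dione | CC(=O)CC(=O)c1ccc(OCC=C)cc1OCC=C | intermediate
5 | prenyl bromide (1-bromo-3-methylbut-2-ene) | CC(C)=CCBr | starting material
6 | 1-[2,4-bis(allyloxy)phenyl]-2-(3-methylbut-2-enyl)butane-1,3-dione | CC(=O)C(CC=C(C)C)C(=O)c1ccc(OCC=C)cc1OCC=C | intermediate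
7 | diethyl oxalate | CCOC(=O)C(=O)OCC | starting material
8 | ethyl 6-[2,4-bis(allyloxy)phenyl]-5-(3-methylbut-2-enyl)-2,4,6-trioxohexanoate | CCOC(=O)C(=O)CC(=O)C(CC=C(C)C)C(=O)c1ccc(OCC=C)cc1OCC=C | intermediate (not isolated)
9 | ethyl 6-[2,4-bis(allyloxy)phenyl]-5-(3-methylbut-2-enyl)-4-oxo-4H-pyran-2-carboxylate | CCOC(=O)c1cc(=O)c(CC=C(C)C)c(-c2ccc(OCC=C)cc2OCC=C)o1 | intermediate
10 | 6-[2,4-bis(allyloxy)phenyl]-5-(3-methylbut-2-enyl)-4-oxo-4H-pyran-2-carboxylic acid | OC(=O)c1cc(=O)c(CC=C(C)C)c(-c2ccc(OCC=C)cc2OCC=C)o1 | intermediate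
11 | 6-[2,4-bis(allyloxy)phenyl]-5-(3-methylbut-2-enyl)-4-oxo-4H-pyran-2-carbonyl chloride | ClC(=O)c1cc(=O)c(CC=C(C)C)c(-c2ccc(OCC=C)cc2OCC=C)o1 | intermediate (not isolated)
12 | 2-[2,4-bis(allyloxy)phenyl]-6-(2-diazoacetyl)-3-(3-methylbut-2-enyl)-4H-pyran-4-one | [N-]=[N+]=CC(=O)c1cc(=O)c(CC=C(C)C)c(-c2ccc(OCC=C)cc2OCC=C)o1 | intermediate
13 | chloroacetaldehyde dimethyl acetal | COC(CCl)OC | starting material
14 | methoxyacetylene | COC#C | intermediate
15 | (R)-2-isopropyloxirane | CC(C)[C@@H]1CO1 | starting material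
16 | lithium methoxyacetylide | [Li]C#COC | intermediate (not isolated)
17 | (4S)-1-methoxy-5-methylhex-1-yn-4-ol | COC#CC[C@H](O)C(C)C | intermediate
18 | tert-butyl{[(4S)-1-methoxy-5-methylhex-1-yn-4-yl]oxy}dimethylsilane | COC#CC[C@H](O[Si](C)(C)C(C)(C)C)C(C)C | intermediate
19 | {6-[2,4-bis(allyloxy)phenyl]-5-(3-methylbut-2-enyl)-4-oxo-4H-pyran-2-yl}ketene | O=C=Cc1cc(=O)c(CC=C(C)C)c(-c2ccc(OCC=C)cc2OCC=C)o1 | intermediate (not isolated)
20 | 4-{6-[2,4-bis(allyloxy)phenyl]-5-(3-methylbut-2-enyl)-4-oxo-4H-pyran-2-yl}-2-[(2S)-2-(tert-butyldimethylsilyloxy)-3-methylbutyl]-3-methoxycyclobut-2-en-1-one (both C4 epimers) | COC1=C(C[C@H](O[Si](C)(C)C(C)(C)C)C(C)C)C(=O)C1c1cc(=O)c(CC=C(C)C)c(-c2ccc(OCC=C)cc2OCC=C)o1 | intermediate (not isolated)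
21 | (3E)-4-{6-[2,4-bis(allyloxy)phenyl]-5-(3-methylbut-2-enyl)-4-oxo-4H-pyran-2-yl}-2-[(2S)-2-(tert-butyldimethylsilyloxy)-3-methylbutyl]-3-methoxybuta-1,3-dien-1-one | CO/C(=C/c1cc(=O)c(CC=C(C)C)c(-c2ccc(OCC=C)cc2OCC=C)o1)C(=C=O)C[C@H](O[Si](C)(C)C(C)(C)C)C(C)C | intermediate (not isolated)
22 | 2-[2,4-bis(allyloxy)phenyl]-6-[(2S)-2-(tert-butyldimethylsilyloxy)-3-methylbutyl]-5-hydroxy-7-methoxy-3-(3-methylbut-2-enyl)-4H-chromen-4-one | COc1cc2oc(-c3ccc(OCC=C)cc3OCC=C)c(CC=C(C)C)c(=O)c2c(O)c1C[C@H](O[Si](C)(C)C(C)(C)C)C(C)C | intermediate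
23 | 2-[2,4-bis(allyloxy)phenyl]-5-hydroxy-6-[(2S)-2-hydroxy-3-methylbutyl]-7-methoxy-3-(3-methylbut-2-enyl)-4H-chromen-4-one | COc1cc2oc(-c3ccc(OCC=C)cc3OCC=C)c(CC=C(C)C)c(=O)c2c(O)c1C[C@H](O)C(C)C | intermediate
24 | 2-[2,4-bis(allyloxy)phenyl]-5-hydroxy-7-methoxy-6-(3-methyl-2-oxobutyl)-3-(3-methylbut-2-enyl)-4H-chromen-4-one | COc1cc2oc(-c3ccc(OCC=C)cc3OCC=C)c(CC=C(C)C)c(=O)c2c(O)c1CC(=O)C(C)C | intermediate
25 | 2-(2,4-dihydroxyphenyl)-5-hydroxy-7-methoxy-6-(3-methyl-2-oxobutyl)-3-(3-methylbut-2-enyl)-4H-chromen-4-one (CNP0291994.0, achiral) | COc1cc2oc(-c3ccc(O)cc3O)c(CC=C(C)C)c(=O)c2c(O)c1CC(=O)C(C)C | target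

Total step count: 13.
Longest linear sequence: 10 steps (steps 1–6 and 10–13, from 1 to 25); steps 7–9 make the alkyne branch.

Steps most likely to fail

Step 10 (ring A benzannulation). The photogenerated ketene may be lost to dimerisation or to carbene-type side reactions before the ynol ether intercepts it, or the sequence may stall at the cyclobutenone because closure onto the pyranone C5=C6 bond is too slow. The fallback uses known chemistry: ring A is taken from a symmetry-labelled arene and the pyranone ring is closed last. It sets out from acetophenone 2 and epoxide 15 and comes back to the route at 22. Commercial 3,5-dimethoxyphenol is silylated (TIPSCl, imidazole, DMF) to (3,5-dimethoxyphenoxy)tri(propan-2-yl)silane F1. Lithiation between the two methoxy groups (n-BuLi, THF, 0 °C) and BF3·OEt2-assisted opening of 15 at −78 °C should give (2S)-1-[2,6-dimethoxy-4-(triisopropylsilyloxy)phenyl]-3-methylbutan-2-ol F2, which is silylated (TBSCl, imidazole) to the bis-silyl ether F3. Bromination at one of the two equivalent free ring positions (NBS, MeCN, 0 °C) gives aryl bromide F4, and bromine–lithium exchange (n-BuLi, THF, −78 °C) with DMF quench gives 3-[(2S)-2-(tert-butyldimethylsilyloxy)-3-methylbutyl]-2,4-dimethoxy-6-(triisopropylsilyloxy)benzaldehyde F5. Separately, 2 is α-prenylated (LiN(iPr)2, THF, −78 °C, then prenyl bromide 5) to 1-[2,4-bis(allyloxy)phenyl]-5-methylhex-4-en-1-one F6. Its lithium enolate adds to F5 to give the β-hydroxy ketone F7 (diastereomer mixture), and Dess–Martin oxidation gives the 1,3-diketone F8. One equivalent of TBAF at 0 °C should remove the aryl silyl group selectively to give the phenol diketone F9 (not isolated), and warm acetic acid closes the pyranone through this single free hydroxyl to the 5,7-dimethoxyflavone F10. Chelation-assisted cleavage of the 5-methyl ether (MgI2·OEt2, toluene, 80 °C) then gives 22. The 6-alkyl position is fixed by the symmetry of F1 to F3, and the one silylated oxygen, which becomes O1, settles which oxygen ends as the 5-OH.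

Step 4 (oxalylation and pyranone closure). The dianion may add a second time to the very electrophilic α-keto ester as it forms, and the pyranone ester may later suffer ring opening during the saponification of step 5. The fallback brings in the carboxyl carbon at the aldehyde oxidation level; it sets out from diketone 6 and comes back at acid 10, bypassing ester 9 and step 5. The same dianion of 6 is acylated with ethyl diethoxyacetate to 1-[2,4-bis(allyloxy)phenyl]-6,6-diethoxy-2-(3-methylbut-2-enyl)hexane-1,3,5-trione F11, whose acetal-flanked ketone is far less prone to a second addition. Warm acetic acid closes it to 2-[2,4-bis(allyloxy)phenyl]-6-(diethoxymethyl)-3-(3-methylbut-2-enyl)-4H-pyran-4-one F12, and aqueous HCl in THF at 40 °C frees 6-[2,4-bis(allyloxy)phenyl]-5-(3-methylbut-2-enyl)-4-oxo-4H-pyran-2-carbaldehyde F13. A Pinnick oxidation (NaClO2, NaH2PO4, 2-methylbut-2-ene, t-BuOH/H2O) then gives 10 without any hydroxide treatment of the pyranone.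

Step 6 (diazoketone formation). Diazomethane may add as a dipole across the electron-poor pyranone double bond, or attack the ring, faster than it is acylated. The fallback installs the diazo group by diazo transfer instead; it sets out from acid 10 (through its chloride 11) and comes back at 12. Chloride 11 is treated with Me2CuLi (THF, −78 °C) to give 6-acetyl-2-[2,4-bis(allyloxy)phenyl]-3-(3-methylbut-2-enyl)-4H-pyran-4-one F14. Its lithium enolate (LiN(SiMe3)2, THF, −78 °C) is trifluoroacetylated with 2,2,2-trifluoroethyl trifluoroacetate to the trifluoroacetyl diketone F15 (not isolated). Methanesulfonyl azide with Et3N and water in MeCN then transfers the diazo group with loss of the trifluoroacetyl unit, giving 12.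

Further compounds
F1 | step 10 | (3,5-dimethoxyphenoxy)tri(propan-2-yl)silane | COc1cc(OC)cc(O[Si](C(C)C)(C(C)C)C(C)C)c1
F2 | step 10 | (2S)-1-[2,6-dimethoxy-4-(triisopropylsilyloxy)phenyl]-3-methylbutan-2-ol | COc1cc(O[Si](C(C)C)(C(C)C)C(C)C)cc(OC)c1C[C@H](O)C(C)C
F3 | step 10 | tert-butyl{[(2S)-1-[2,6-dimethoxy-4-(triisopropylsilyloxy)phenyl]-3-methylbutan-2-yl]oxy}dimethylsilane | COc1cc(O[Si](C(C)C)(C(C)C)C(C)C)cc(OC)c1C[C@H](O[Si](C)(C)C(C)(C)C)C(C)C
F4 | step 10 | {2-bromo-4-[(2S)-2-(tert-butyldimethylsilyloxy)-3-methylbutyl]-3,5-dimethoxyphenoxy}tri(propan-2-yl)silane | COc1cc(O[Si](C(C)C)(C(C)C)C(C)C)c(Br)c(OC)c1C[C@H](O[Si](C)(C)C(C)(C)C)C(C)C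
F5 | step 10 | 3-[(2S)-2-(tert-butyldimethylsilyloxy)-3-methylbutyl]-2,4-dimethoxy-6-(triisopropylsilyloxy)benzaldehyde | COc1cc(O[Si](C(C)C)(C(C)C)C(C)C)c(C=O)c(OC)c1C[C@H](O[Si](C)(C)C(C)(C)C)C(C)C
F6 | step 10 | 1-[2,4-bis(allyloxy)phenyl]-5-methylhex-4-en-1-one | CC(C)=CCCC(=O)c1ccc(OCC=C)cc1OCC=C
F7 | step 10 | 1-[2,4-bis(allyloxy)phenyl]-3-{3-[(2S)-2-(tert-butyldimethylsilyloxy)-3-methylbutyl]-2,4-dimethoxy-6-(triisopropylsilyloxy)phenyl}-3-hydroxy-2-(3-methylbut-2-enyl)propan-1-one (diastereomer mixture at C2 and C3) | CC(C)=CCC(C(O)c1c(O[Si](C(C)C)(C(C)C)C(C)C)cc(OC)c(C[C@H](O[Si](C)(C)C(C)(C)C)C(C)C)c1OC)C(=O)c1ccc(OCC=C)cc1OCC=C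
F8 | step 10 | 1-[2,4-bis(allyloxy)phenyl]-3-{3-[(2S)-2-(tert-butyldimethylsilyloxy)-3-methylbutyl]-2,4-dimethoxy-6-(triisopropylsilyloxy)phenyl}-2-(3-methylbut-2-enyl)propane-1,3-dione | CC(C)=CCC(C(=O)c1c(O[Si](C(C)C)(C(C)C)C(C)C)cc(OC)c(C[C@H](O[Si](C)(C)C(C)(C)C)C(C)C)c1OC)C(=O)c1ccc(OCC=C)cc1OCC=C
F9 | step 10 | 1-[2,4-bis(allyloxy)phenyl]-3-{3-[(2S)-2-(tert-butyldimethylsilyloxy)-3-methylbutyl]-6-hydroxy-2,4-dimethoxyphenyl}-2-(3-methylbut-2-enyl)propane-1,3-dione | CC(C)=CCC(C(=O)c1c(O)cc(OC)c(C[C@H](O[Si](C)(C)C(C)(C)C)C(C)C)c1OC)C(=O)c1ccc(OCC=C)cc1OCC=C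
F10 | step 10 | 2-[2,4-bis(allyloxy)phenyl]-6-[(2S)-2-(tert-butyldimethylsilyloxy)-3-methylbutyl]-5,7-dimethoxy-3-(3-methylbut-2-enyl)-4H-chromen-4-one | COc1cc2oc(-c3ccc(OCC=C)cc3OCC=C)c(CC=C(C)C)c(=O)c2c(OC)c1C[C@H](O[Si](C)(C)C(C)(C)C)C(C)C
F11 | step 4 | 1-[2,4-bis(allyloxy)phenyl]-6,6-diethoxy-2-(3-methylbut-2-enyl)hexane-1,3,5-trione | CCOC(OCC)C(=O)CC(=O)C(CC=C(C)C)C(=O)c1ccc(OCC=C)cc1OCC=C
F12 | step 4 | 2-[2,4-bis(allyloxy)phenyl]-6-(diethoxymethyl)-3-(3-methylbut-2-enyl)-4H-pyran-4-one | CCOC(OCC)c1cc(=O)c(CC=C(C)C)c(-c2ccc(OCC=C)cc2OCC=C)o1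
F13 | step 4 | 6-[2,4-bis(allyloxy)phenyl]-5-(3-methylbut-2-enyl)-4-oxo-4H-pyran-2-carbaldehyde | O=Cc1cc(=O)c(CC=C(C)C)c(-c2ccc(OCC=C)cc2OCC=C)o1
F14 | step 6 | 6-acetyl-2-[2,4-bis(allyloxy)phenyl]-3-(3-methylbut-2-enyl)-4H-pyran-4-one | CC(=O)c1cc(=O)c(CC=C(C)C)c(-c2ccc(OCC=C)cc2OCC=C)o1
F15 | step 6 | 1-{6-[2,4-bis(allyloxy)phenyl]-5-(3-methylbut-2-enyl)-4-oxo-4H-pyran-2-yl}-4,4,4-trifluorobutane-1,3-dione | O=C(CC(=O)C(F)(F)F)c1cc(=O)c(CC=C(C)C)c(-c2ccc(OCC=C)cc2OCC=C)o1
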